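# Proposed synthesis of CNP0252244.1 by a site-selective tetrahydrofuran-to-tetralin ring switch on a bis-tetrahydrofuran biaryl

## Analysis of the target

The target is an unsymmetrical biaryl dimer of two lignan units. Rings C and D form a 2,2'-dihydroxy-3,3'-dimethoxybiphenyl, and each carries one side unit para to its phenol. Ring C is bonded to C2 of a tetrahydrofuran (ring B: O1, C2, C3 with CH2OH, C4 with OH and the CH2 of the 3-hydroxy-4-methoxyphenyl ring A, C5). Ring D is bonded to C1' of an aryltetralin (carbocycle E: C1', C2' with CH2OH, C3' with OH and CH2OH, C4'; fused through C4a'/C8a' to ring F, which has OMe on C6' and OH on C7'). There are six stereocentres. In ring B they are C2 (S), C3 (R) and C4 (S), with ring C trans to the C3 CH2OH and that CH2OH trans to the tertiary OH. In ring E they are C1' (S), C2' (S) and C3' (S), with ring D trans to the C2' CH2OH. The biaryl axis has only two ortho substituents and is taken as freely rotating. The sensitive features are four phenols (two of them an easily oxidized biphenol), five aliphatic hydroxyls, and benzylic C–O and C–C bonds para to phenol oxygen that ionize in acid. The difficulty is that the two halves have different ring systems and different arene patterns, each holds a tertiary carbinol, and one of four phenols has to be told apart from the others. The strategy rests on one feature. C1', C2', C3' and the C3' hydroxymethyl group of ring E are C2, C3, C4 and C5–O1 of a tetrahydrofuran with the same configuration as ring B, opened at O1–C2 and bonded from C2 to the arene instead. The carbon that becomes C8a' lies ortho to the ring F CH2 and para to the C6' methoxy. Ring A has its methoxy para to its own CH2, so its carbons next to the CH2 are reached only by the 3-oxygen, which can be switched off as an ester.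

## Retrosynthetic reasoning

**28 from 27.** The O–acetyl bond on ring A is cut first. The acetate is there only for the step before it, and its removal by mild base asks nothing of the rest of the molecule.

**27 from 26.** C1'–C8a' is cut and C1' is rejoined to the oxygen of the C3' hydroxymethyl group, which turns ring E back into a second tetrahydrofuran. This is the place to cut because both halves of 26 then become the same (2S,3R,4S) unit and differ only in the arene on the C4 benzyl group. Forward, acid has to ionize the C2–O1 bond of the ring D tetrahydrofuran, and the vanillyl carbon para to its methoxy has to trap the cation. The same acid ionizes the ring C tetrahydrofuran as well, which must only reclose. Ring A therefore enters as an aryl acetate, so that its one position para to oxygen is para to an ester oxygen and reacts far more slowly.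

**26 from 25, 24 and 23.** The phenols of rings C, D and F are carried as benzyl ethers and the ring A phenol as an allyl ether. The allyl group can be taken off alone, the single free phenol of 24 can be acetylated as its phenoxide beside the alcohols, and hydrogenolysis then frees the other three phenols without touching the acetate. These three operations are the price for telling ring A from ring F.

**23 from 17 and 21 (through 22).** The C5–C5' biaryl bond is cut, giving two aryl bromides that differ only in the benzyl arene. Each half is then made and purified alone, and the same bromo aldehyde 13 serves both. Growing both chains one after the other on a ready-made biaryl dialdehyde was weighed and set aside. The second enolate addition would meet the base-labile ester-lactone of the first half, the dialdehyde would need desymmetrizing, and every stereochemical step would run on the full skeleton.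

**17 from 16, and 21 from 20.** O1–C2 is cut to a benzylic carbinol and the C5 hydroxyl. Forward, mild acid ionizes the carbinol para to the benzyloxy group and the C5 hydroxyl closes the five-membered ring. The benzylic centre is made at this point, trans to the C3 substituent, so the configuration of the carbinol does not matter.

**16 from 15, and 15 from 7 and 13 (through 14); likewise 20 from 19, and 19 from 11 and 13 (through 18).** The three CH2OH/CH–OH carbons are traced back to a lactone ester, and C2–C3 is cut as an aldol bond between the aldehyde 13 and the dianion of the malate diester. The forward reaction has to set C3 relative to the C4 carbinol, which the chelated dianion does by reacting anti to the C4 oxygen.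

**7 from 6, 6 from 2 and 5, and 2 from 1; likewise 11 from 10, and 10 from 2 and 9.** The C4–CH2Ar bond is cut. The carbinol carbon of L-malic acid 1 is stored in the cis dioxolanone 2, whose enolate is benzylated trans to the tert-butyl group, so the benzyl group replaces hydrogen with retention. L-Malic acid then supplies C4 of both halves with the required S configuration.

**5 from 4 and 3; 9 from 8; 13 from 12.** These are simple O-alkylations and alcohol-to-bromide exchanges on catalogue phenols.

## Alternatives that were turned down

**Alternative 1:** The disconnection is C1'–C2' of the tetralin, made on a biaryl that is present from the start. The dianion of the malate diester also used here (11) would add to the free formyl group of the mono-acetal biaryl dialdehyde A1, and lactonization would give the γ-lactone A2. Reduction and a forcing acid step would then close ring E straight from the carbinol.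
- For it: one chirality source, C2' set against C3' in the bond-forming step, and no selection between two tetrahydrofurans, because the ring A half does not yet exist when the tetralin is closed. On that last point it is stronger than the chosen route.
- Against it for this target: the second chain must be grown on the unveiled aldehyde of a substrate that already carries the polyol tetralin, which needs extra protection or excess dianion. A1 needs a desymmetrized biaryl. Every stereochemical step after A2 runs on the full skeleton.
- Comparison: the chosen route uses the same aldol as a feeder reaction, but twice on a simple bromo aldehyde. It offers convergence and one three-step protocol for both halves, and pays with the site-selectivity demand of one late step.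

**Alternative 2:** The disconnection is the bond between C4 and the ring A benzylic carbon, made together with the tertiary carbinol. Irradiation of the tetrahydrofuran-4-one A3 would let the excited ketone abstract a benzylic hydrogen from the isovanillyl ether on its C3 arm, and radical recombination would give the cis-fused furofuranol A4. Reductive cleavage of the ring A benzylic C–O bond of A4 would then leave the benzyl carbinol pattern of ring B.
- For it: the quaternary carbinol and its benzyl C–C bond form in one step, the cis ring fusion is enforced, and no base-labile lactone is involved. In bond economy at C4 it is the more elegant.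
- Against it: the hydrogen abstraction through a seven-membered transition state has to compete with Norrish α-cleavage of an α-alkoxy ketone. All stereocontrol hangs on one centre of A3 that must be made enantiopure by other means. The later reduction must distinguish two benzylic C–O bonds. The tetralin half is not addressed at all.
- Comparison: the chosen route gets C4 from the chiral pool by an alkylation of known sense, and the same sequence serves both halves.

**Alternative 3:** The disconnection is C2'–C3' of ring E. SmI2 would turn the α-bromo ester A5 into its samarium enolate, which would add to the side-chain ketone and give the β-hydroxy ester A6.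
- For it: the carbocycle closes without acid, so no arene has to be chosen and no cation is formed beside electron-rich rings. A samarium chelate should place the C3' oxygen and the C2' ester cis, as needed. In independence from arene electronics it is stronger than the chosen route.
- Against it: C1' must be installed beforehand as an enantioenriched diarylmethine, and C2'/C3' must then be relayed from it. The α-benzyloxy ketone of A5 is itself liable to reductive C–O cleavage by SmI2. The ring A half still needs its own synthesis, so the step count is clearly higher.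
- Comparison: the chosen route derives all three tetralin centres from one malate unit plus one closure controlled by the neighbouring centre.

Key step: step 20

## Remarks on the chemistry

- 3, 8 and 12 are taken as catalogue compounds; 3 and 8 are one or two routine steps from isovanillin and vanillin.
- The benzylic carbinol centre of 14–16 and 18–20 is drawn as the expected epimer; steps 12 and 15 pass through the benzylic cation, so either epimer serves.

## Route

**Step 1**
Reactants: 1 L-malic acid
Product: 2 2-[(2S,4S)-2-tert-butyl-5-oxo-1,3-dioxolan-4-yl]acetic acid (cis)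
Conditions: pivalaldehyde, TsOH (cat.), H2SO4 (cat.), pentane, reflux, water separator; recrystallization
Reagents that add atoms: pivalaldehyde, CC(C)(C)C=O
Why: Acid-catalysed acetalization of the α-hydroxy acid unit closes the five-membered dioxolanone; the cis isomer is favoured and crystalline, and the malic acid stereocentre is not touched.

**Step 2**
Reactants: 3 3-hydroxy-4-methoxybenzyl alcohol (isovanillyl alcohol)
Product: 4 [4-methoxy-3-(prop-2-enyloxy)phenyl]methanol
Conditions: allyl bromide (1.1 equiv), K2CO3, acetone, reflux
Reagents that add atoms: allyl bromide, C=CCBr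
Why: Williamson etherification; K2CO3 deprotonates only the phenol, so the benzylic alcohol stays free.

**Step 3**
Reactants: 4 [4-methoxy-3-(prop-2-enyloxy)phenyl]methanol
Product: 5 4-(bromomethyl)-1-methoxy-2-(prop-2-enyloxy)benzene
Conditions: PBr3 (0.4 equiv), Et2O, 0 °C; used at once
Reagents that add atoms: phosphorus tribromide, BrP(Br)Br
Why: Standard conversion of an electron-rich benzylic alcohol into the bromide; the allyl ether is inert.

**Step 4**
Reactants: 2 the cis dioxolanone acid; 5 the allyloxy benzyl bromide
Product: 6 2-[(2S,4S)-2-tert-butyl-4-{[4-methoxy-3-(prop-2-enyloxy)phenyl]methyl}-5-oxo-1,3-dioxolan-4-yl]acetic acid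
Conditions: LiN(SiMe3)2 (2.1 equiv), THF, −78 °C; 5, −78 → −20 °C; aq. HCl
Reagents that add atoms: none
Why: Enolate alkylation of the carboxylate–dioxolanone dianion (self-regeneration of a stereocentre); the bromide enters trans to the tert-butyl group, so benzyl replaces hydrogen with retention and the quaternary centre is S.

**Step 5**
Reactants: 6 the benzylated dioxolanone acid
Product: 7 dimethyl (2S)-2-hydroxy-2-{[4-methoxy-3-(prop-2-enyloxy)phenyl]methyl}butanedioate
Conditions: HCl (1.25 M in MeOH), reflux
Reagents that add atoms: methanol, CO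
Why: Acid-catalysed methanolysis of the dioxolanone together with Fischer esterification of the side-chain acid; the quaternary carbinol cannot epimerize.

**Step 6**
Reactants: 8 [4-(benzyloxy)-3-methoxyphenyl]methanol
Product: 9 1-(benzyloxy)-4-(bromomethyl)-2-methoxybenzene
Conditions: PBr3 (0.4 equiv), Et2O, 0 °C; used at once
Reagents that add atoms: phosphorus tribromide, BrP(Br)Br
Why: Same alcohol-to-bromide exchange as step 3.

**Step 7**
Reactants: 2 the cis dioxolanone acid; 9 the benzyloxy benzyl bromide
Product: 10 2-[(2S,4S)-4-{[4-(benzyloxy)-3-methoxyphenyl]methyl}-2-tert-butyl-5-oxo-1,3-dioxolan-4-yl]acetic acid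
Conditions: LiN(SiMe3)2 (2.1 equiv), THF, −78 °C; 9, −78 → −20 °C; aq. HCl
Reagents that add atoms: none
Why: Same dianion alkylation as step 4, trans to the tert-butyl group, giving the S quaternary centre with retention.

**Step 8**
Reactants: 10 the benzylated dioxolanone acid
Product: 11 dimethyl (2S)-2-{[4-(benzyloxy)-3-methoxyphenyl]methyl}-2-hydroxybutanedioate
Conditions: HCl (1.25 M in MeOH), reflux
Reagents that add atoms: methanol, CO
Why: Same methanolysis and esterification as step 5; aryl benzyl ethers survive methanolic HCl.

**Step 9**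
Reactants: 12 5-bromovanillin
Product: 13 4-(benzyloxy)-3-bromo-5-methoxybenzaldehyde
Conditions: benzyl bromide, K2CO3, DMF, 60 °C
Reagents that add atoms: benzyl bromide, BrCc1ccccc1
Why: Williamson etherification of the phenol; the benzyl ether later supports benzylic ionization and is removable by hydrogenolysis.

**Step 10**
Reactants: 7 the ring A malate diester; 13 the bromo aldehyde
Product: 15 methyl (2S,3R,4S)-2-[4-(benzyloxy)-3-bromo-5-methoxyphenyl]-4-hydroxy-4-{[4-methoxy-3-(prop-2-enyloxy)phenyl]methyl}-5-oxooxolane-3-carboxylate, via lithium aldolate 14 (not isolated)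
Conditions: LiN(iPr)2 (2.2 equiv), THF, −78 °C; 13, −78 → −30 °C; AcOH
Reagents that add atoms: none
Why: Aldol addition of the chelated alkoxide–enolate dianion of the malate, followed by lactonization of the new benzylic alkoxide onto the ester at the carbinol carbon. C3 is set by attack anti to the C4 oxygen of the chelate, the sense known for alkylations of such dianions. The benzylic centre is drawn trans but is re-formed in step 12, and any unlactonized 14 gives the same tetraol in step 11.

**Step 11**
Reactants: 15 the ring A/C lactone ester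
Product: 16 (2S,3R)-3-[(S)-[4-(benzyloxy)-3-bromo-5-methoxyphenyl](hydroxy)methyl]-2-{[4-methoxy-3-(prop-2-enyloxy)phenyl]methyl}butane-1,2,4-triol
Conditions: LiAlH4 (4 equiv), THF, 0 °C; H2O, aq. NaOH work-up
Reagents that add atoms: none
Why: Hydride reduction of lactone and ester to the tetraol; the aryl bromide, allyl ether and benzyl ether are inert at 0 °C and no stereocentre is touched.

**Step 12**
Reactants: 16 the ring A/C tetraol
Product: 17 (3S,4R,5S)-5-[4-(benzyloxy)-3-bromo-5-methoxyphenyl]-4-(hydroxymethyl)-3-{[4-methoxy-3-(prop-2-enyloxy)phenyl]methyl}oxolan-3-ol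
Conditions: camphorsulfonic acid (0.2 equiv), CH2Cl2, 0 °C → rt; Et3N quench at full conversion
Reagents that add atoms: none
Why: Acid-catalysed cycloetherification through the para-benzyloxybenzyl cation; the C5 hydroxyl is the only oxygen that can close a strain-free ring, and this O-capture is faster than C-alkylation of ring A. The aryl group settles trans to the C3 CH2OH (2S) from either carbinol epimer, because closure is reversible and the trans ring is the less crowded.

**Step 13**
Reactants: 11 the ring F malate diester; 13 the bromo aldehyde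
Product: 19 methyl (2S,3R,4S)-2-[4-(benzyloxy)-3-bromo-5-methoxyphenyl]-4-{[4-(benzyloxy)-3-methoxyphenyl]methyl}-4-hydroxy-5-oxooxolane-3-carboxylate, via lithium aldolate 18 (not isolated)
Conditions: LiN(iPr)2 (2.2 equiv), THF, −78 °C; 13, −78 → −30 °C; AcOH
Reagents that add atoms: none
Why: Same malate dianion aldol–lactonization as step 10, with C3 set anti to the C4 oxygen.

**Step 14**
Reactants: 19 the ring D/F lactone ester
Product: 20 (2S,3R)-3-[(S)-[4-(benzyloxy)-3-bromo-5-methoxyphenyl](hydroxy)methyl]-2-{[4-(benzyloxy)-3-methoxyphenyl]methyl}butane-1,2,4-triol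
Conditions: LiAlH4 (4 equiv), THF, 0 °C; H2O, aq. NaOH work-up
Reagents that add atoms: none
Why: Same hydride reduction as step 11.

**Step 15**
Reactants: 20 the ring D/F tetraol
Product: 21 (3S,4R,5S)-5-[4-(benzyloxy)-3-bromo-5-methoxyphenyl]-3-{[4-(benzyloxy)-3-methoxyphenyl]methyl}-4-(hydroxymethyl)oxolan-3-ol
Conditions: camphorsulfonic acid (0.2 equiv), CH2Cl2, 0 °C → rt; Et3N quench at full conversion
Reagents that add atoms: none
Why: Same kinetic cycloetherification as step 12. The tetrahydrofuran is the faster-formed product and is kept by quenching before the slower, irreversible Friedel–Crafts closure onto the vanillyl ring sets in.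

**Step 16**
Reactants: 21 the ring D/F bromo tetrahydrofuran; 17 the ring A/C bromo tetrahydrofuran
Product: 23 (3S,4R,5S)-5-{2,2'-bis(benzyloxy)-5'-[(2S,3R,4S)-4-{[4-(benzyloxy)-3-methoxyphenyl]methyl}-4-hydroxy-3-(hydroxymethyl)oxolan-2-yl]-3,3'-dimethoxy-[1,1'-biphenyl]-5-yl}-4-(hydroxymethyl)-3-{[4-methoxy-3-(prop-2-enyloxy)phenyl]methyl}oxolan-3-ol, via pinacol boronate 22 (not isolated)
Conditions: 21, B2pin2 (1.05 equiv), Pd(dppf)Cl2 (5 mol %), KOAc, 1,4-dioxane, 90 °C; then 17, aq. K3PO4, 90 °C
Reagents that add atoms: bis(pinacolato)diboron, CC1(C)OB(OC1(C)C)B1OC(C)(C)C(C)(C)O1 (its boryl group is carried by 22 only)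
Why: Miyaura borylation followed in the same pot by Suzuki–Miyaura coupling; each partner has one ortho substituent, so the biaryl forms without a stable axis. Free alcohols are tolerated, and any allyl ether lost under the coupling conditions gives 24, the next intermediate.

**Step 17**
Reactants: 23 the allyl tris-benzyl bis-tetrahydrofuran
Product: 24 the ring A phenol (as 23 with 3-hydroxy-4-methoxybenzyl on C4 of the ring C tetrahydrofuran)
Conditions: Pd(PPh3)4 (5 mol %), morpholine, THF, rt
Reagents that add atoms: none
Why: Tsuji–Trost deallylation; zerovalent palladium ionizes only the allyl aryl ether and morpholine takes up the allyl group, leaving the benzyl ethers and alcohols alone.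

**Step 18**
Reactants: 24 the ring A phenol
Product: 25 the ring A acetate (as 24 with 3-acetoxy-4-methoxybenzyl)
Conditions: Ac2O (1.1 equiv), K2CO3, acetone, 0 °C → rt
Reagents that add atoms: acetic anhydride, CC(=O)OC(C)=O
Why: Chemoselective O-acetylation of the only phenol through its phenoxide; without an acylation catalyst the neutral primary and tertiary alcohols react much more slowly with one equivalent of anhydride.

**Step 19**
Reactants: 25 the tris-benzyl ring A acetate
Product: 26 the bis-tetrahydrofuran precursor (ring A acetate; phenols of rings C, D and F free; both tetrahydrofurans 2S,3R,4S)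
Conditions: H2 (1 atm), Pd/C (10 wt %), EtOAc–THF, rt; stopped after three equivalents
Reagents that add atoms: none
Why: Hydrogenolysis of the three aryl benzyl ethers, which are cleaved much faster than the dialkyl benzylic C2–O1 bonds of the rings; the aryl acetate is untouched.

**Step 20**
Reactants: 26 the bis-tetrahydrofuran precursor
Product: 27 the tetralin–tetrahydrofuran dimer with ring A acetate (1'S,2'S,3'S; 2S,3R,4S)
Conditions: TFA (5 equiv), CH2Cl2–(CF3)2CHOH (4:1), 0.005 M, 0 °C → rt; aq. NaHCO3 at full conversion
Reagents that add atoms: none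
Why: TFA protonates O1 of both tetrahydrofurans, and each C2–O1 bond para to a free phenol ionizes reversibly to a para-hydroxybenzyl cation with its C5 hydroxymethyl group set free. In the ring D half the cation is attacked by the vanillyl carbon para to the methoxy and ortho to the benzylic CH2, a 6-endo cation–arene (Friedel–Crafts) closure that forms C1'–C8a' and ring E; rearomatization makes it irreversible, so the reversible O-closure drains into the tetralin. The closest known reaction is the acid-induced isomerization of olivil-type 2-aryl-4-benzyltetrahydrofuran-4-ols to cycloolivil-type aryltetralins. C1' is the only new stereocentre: in the chair-like transition state ring D lies pseudo-equatorial and trans to the C2' CH2OH, giving 1'S, while C2' and C3' are the unchanged C3 and C4 of the opened ring. The step needs selectivity between the halves, and ring electronics supply it: in ring A the carbons next to the CH2 are activated only by the acetoxy oxygen, so the ring C cation recloses to the 2,3-trans tetrahydrofuran faster than it alkylates ring A. Within ring F the unhindered carbon para to the methoxy is preferred over the flanked carbon ortho to it. High dilution in a non-nucleophilic, cation-stabilizing medium suppresses intermolecular alkylation, and TFA without an alcohol leaves the aryl acetate in place.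

**Step 21**
Reactants: 27 the tetralin–tetrahydrofuran dimer with ring A acetate
Product: 28 CNP0252244.1
Conditions: K2CO3 (0.3 equiv), MeOH, 0 °C, argon; AcOH
Reagents that add atoms: none
Why: Base-catalysed methanolysis of the aryl acetate; no stereocentre is base-labile, and exclusion of air protects the biphenol.

## Compound list

1 | L-malic acid, (S)-2-hydroxybutanedioic acid | OC(=O)C[C@H](O)C(=O)O | starting material
2 | 2-[(2S,4S)-2-tert-butyl-5-oxo-1,3-dioxolan-4-yl]acetic acid (cis) | CC(C)(C)[C@H]1O[C@@H](CC(=O)O)C(=O)O1 | intermediate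
3 | 3-hydroxy-4-methoxybenzyl alcohol | COc1ccc(CO)cc1O | starting material
4 | [4-methoxy-3-(prop-2-enyloxy)phenyl]methanol | COc1ccc(CO)cc1OCC=C | intermediate
5 | 4-(bromomethyl)-1-methoxy-2-(prop-2-enyloxy)benzene | COc1ccc(CBr)cc1OCC=C | intermediate
6 | 2-[(2S,4S)-2-tert-butyl-4-{[4-methoxy-3-(prop-2-enyloxy)phenyl]methyl}-5-oxo-1,3-dioxolan-4-yl]acetic acid | CC(C)(C)[C@H]1O[C@](CC(=O)O)(Cc2ccc(OC)c(OCC=C)c2)C(=O)O1 | intermediate
7 | dimethyl (2S)-2-hydroxy-2-{[4-methoxy-3-(prop-2-enyloxy)phenyl]methyl}butanedioate | COC(=O)C[C@@](O)(Cc1ccc(OC)c(OCC=C)c1)C(=O)OC | intermediate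
8 | [4-(benzyloxy)-3-methoxyphenyl]methanol | COc1cc(CO)ccc1OCc1ccccc1 | starting material
9 | 1-(benzyloxy)-4-(bromomethyl)-2-methoxybenzene | COc1cc(CBr)ccc1OCc1ccccc1 | intermediate
10 | 2-[(2S,4S)-4-{[4-(benzyloxy)-3-methoxyphenyl]methyl}-2-tert-butyl-5-oxo-1,3-dioxolan-4-yl]acetic acid | CC(C)(C)[C@H]1O[C@](CC(=O)O)(Cc2ccc(OCc3ccccc3)c(OC)c2)C(=O)O1 | intermediate
11 | dimethyl (2S)-2-{[4-(benzyloxy)-3-methoxyphenyl]methyl}-2-hydroxybutanedioate | COC(=O)C[C@@](O)(Cc1ccc(OCc2ccccc2)c(OC)c1)C(=O)OC | intermediate
12 | 5-bromovanillin | COc1cc(C=O)cc(Br)c1O | starting material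
13 | 4-(benzyloxy)-3-bromo-5-methoxybenzaldehyde | COc1cc(C=O)cc(Br)c1OCc1ccccc1 | intermediate
14 | lithium aldolate of 7 and 13, drawn as the neutral hydroxy diester (2S,3R; S carbinol); formed in the flask | O[C@H](c1cc(OC)c(OCc2ccccc2)c(Br)c1)[C@@H](C(=O)OC)[C@@](O)(Cc1ccc(OC)c(OCC=C)c1)C(=O)OC | intermediate
15 | methyl (2S,3R,4S)-2-[4-(benzyloxy)-3-bromo-5-methoxyphenyl]-4-hydroxy-4-{[4-methoxy-3-(prop-2-enyloxy)phenyl]methyl}-5-oxooxolane-3-carboxylate | O=C1O[C@H](c2cc(OC)c(OCc3ccccc3)c(Br)c2)[C@@H](C(=O)OC)[C@@]1(O)Cc1ccc(OC)c(OCC=C)c1 | intermediate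
16 | (2S,3R)-3-[(S)-[4-(benzyloxy)-3-bromo-5-methoxyphenyl](hydroxy)methyl]-2-{[4-methoxy-3-(prop-2-enyloxy)phenyl]methyl}butane-1,2,4-triol | O[C@H](c1cc(OC)c(OCc2ccccc2)c(Br)c1)[C@@H](CO)[C@@](O)(Cc1ccc(OC)c(OCC=C)c1)CO | intermediate
17 | (3S,4R,5S)-5-[4-(benzyloxy)-3-bromo-5-methoxyphenyl]-4-(hydroxymethyl)-3-{[4-methoxy-3-(prop-2-enyloxy)phenyl]methyl}oxolan-3-ol | COc1ccc(C[C@@]2(O)CO[C@H](c3cc(OC)c(OCc4ccccc4)c(Br)c3)[C@H]2CO)cc1OCC=C | intermediate
18 | lithium aldolate of 11 and 13, drawn as the neutral hydroxy diester (2S,3R; S carbinol); formed in the flask | O[C@H](c1cc(OC)c(OCc2ccccc2)c(Br)c1)[C@@H](C(=O)OC)[C@@](O)(Cc1ccc(OCc2ccccc2)c(OC)c1)C(=O)OC | intermediate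
19 | methyl (2S,3R,4S)-2-[4-(benzyloxy)-3-bromo-5-methoxyphenyl]-4-{[4-(benzyloxy)-3-methoxyphenyl]methyl}-4-hydroxy-5-oxooxolane-3-carboxylate | O=C1O[C@H](c2cc(OC)c(OCc3ccccc3)c(Br)c2)[C@@H](C(=O)OC)[C@@]1(O)Cc1ccc(OCc2ccccc2)c(OC)c1 | intermediate
20 | (2S,3R)-3-[(S)-[4-(benzyloxy)-3-bromo-5-methoxyphenyl](hydroxy)methyl]-2-{[4-(benzyloxy)-3-methoxyphenyl]methyl}butane-1,2,4-triol | O[C@H](c1cc(OC)c(OCc2ccccc2)c(Br)c1)[C@@H](CO)[C@@](O)(Cc1ccc(OCc2ccccc2)c(OC)c1)CO | intermediate
21 | (3S,4R,5S)-5-[4-(benzyloxy)-3-bromo-5-methoxyphenyl]-3-{[4-(benzyloxy)-3-methoxyphenyl]methyl}-4-(hydroxymethyl)oxolan-3-ol | COc1cc(C[C@@]2(O)CO[C@H](c3cc(OC)c(OCc4ccccc4)c(Br)c3)[C@H]2CO)ccc1OCc1ccccc1 | intermediate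
22 | pinacol boronate of 21 (Br replaced by 4,4,5,5-tetramethyl-1,3,2-dioxaborolan-2-yl); formed in the flask | COc1cc(C[C@@]2(O)CO[C@H](c3cc(OC)c(OCc4ccccc4)c(B4OC(C)(C)C(C)(C)O4)c3)[C@H]2CO)ccc1OCc1ccccc1 | intermediate
23 | bis-tetrahydrofuran biaryl, ring A allyl ether, rings C, D and F benzyl ethers (full name in step 16) | COc1ccc(C[C@@]2(O)CO[C@H](c3cc(OC)c(OCc7ccccc7)c(-c4cc([C@H]5OC[C@](O)(Cc6ccc(OCc7ccccc7)c(OC)c6)[C@@H]5CO)cc(OC)c4OCc4ccccc4)c3)[C@H]2CO)cc1OCC=C | intermediate
24 | bis-tetrahydrofuran biaryl, ring A free phenol, rings C, D and F benzyl ethers | COc1ccc(C[C@@]2(O)CO[C@H](c3cc(OC)c(OCc7ccccc7)c(-c4cc([C@H]5OC[C@](O)(Cc6ccc(OCc7ccccc7)c(OC)c6)[C@@H]5CO)cc(OC)c4OCc4ccccc4)c3)[C@H]2CO)cc1O | intermediate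
25 | bis-tetrahydrofuran biaryl, ring A acetate, rings C, D and F benzyl ethers | COc1ccc(C[C@@]2(O)CO[C@H](c3cc(OC)c(OCc7ccccc7)c(-c4cc([C@H]5OC[C@](O)(Cc6ccc(OCc7ccccc7)c(OC)c6)[C@@H]5CO)cc(OC)c4OCc4ccccc4)c3)[C@H]2CO)cc1OC(C)=O | intermediate
26 | bis-tetrahydrofuran precursor, ring A acetate, phenols of rings C, D and F free, both rings (2S,3R,4S) | COc1ccc(C[C@@]2(O)CO[C@H](c3cc(OC)c(O)c(-c4cc([C@H]5OC[C@](O)(Cc6ccc(O)c(OC)c6)[C@@H]5CO)cc(OC)c4O)c3)[C@H]2CO)cc1OC(C)=O | intermediate
27 | tetralin–tetrahydrofuran dimer, ring A acetate (1'S,2'S,3'S; 2S,3R,4S) | COc1ccc(C[C@@]2(O)CO[C@H](c3cc(OC)c(O)c(-c4cc([C@H]5c6cc(O)c(OC)cc6C[C@@](O)(CO)[C@@H]5CO)cc(OC)c4O)c3)[C@H]2CO)cc1OC(C)=O | intermediate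
28 | CNP0252244.1 | COc1ccc(C[C@@]2(O)CO[C@H](c3cc(OC)c(O)c(-c4cc([C@H]5c6cc(O)c(OC)cc6C[C@@](O)(CO)[C@@H]5CO)cc(OC)c4O)c3)[C@H]2CO)cc1O | target

## Step count and least certain steps

Total: 21 steps. Longest linear sequence: 13 steps (3 → 4 → 5 → 6 → 7 → 15 → 16 → 17 → 23 → 24 → 25 → 26 → 27 → 28; steps 2–5, 10–12 and 16–21).

**Step 20 (key step).**
- What may go wrong: loss of site selectivity through slow Friedel–Crafts closure of the ring C cation onto ring A para to the acetoxy group; acid-induced loss of the acetate, which would unmask that position; intermolecular alkylation of the electron-rich biphenol.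
- Fallback: make the ring switch on the monomer, where only one nucleophilic arene is present. Bromide 21 is treated with TFA in CH2Cl2 to give the bromo aryltetralin F1. Miyaura borylation of F1 gives the tetralin pinacol boronate F2. Suzuki–Miyaura coupling of F2 with 17 gives the allyl tris-benzyl tetralin–tetrahydrofuran dimer F3. Deallylation with Pd(PPh3)4 and morpholine gives the ring A phenol F4, and hydrogenolysis of F4 gives the target. The fallback sets out from 21 and returns at 28.

**Step 10.**
- What may go wrong: poor facial selectivity at C3 of the dianion; base-induced opening of the lactone by elimination of the benzylic carboxylate (the Stobbe pathway); retro-aldol cleavage on warming.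
- Fallback: put C3 under auxiliary control. Acid 6 is coupled through its pivaloyl mixed anhydride with lithiated (S)-4-benzyl-1,3-oxazolidin-2-one to give the imide F5. The Evans syn-aldol of F5 with 13 (Bu2BOTf, iPr2NEt, CH2Cl2, −78 °C) gives the aldol adduct F6, in which both new centres have the configuration of 16. LiBH4 reduction of F6 cleaves the auxiliary and opens the dioxolanone, giving 16. The fallback sets out from 6 and returns at 16.

**Step 13.**
- What may go wrong: the same loss of facial selectivity and lactone opening as in step 10.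
- Fallback: the same auxiliary sequence from acid 10, through the imide F7 and the aldol adduct F8, with LiBH4 reduction to 20. It sets out from 10 and returns at 20.

**Step 12.**
- What may go wrong: premature Friedel–Crafts closure of the benzylic cation onto ring A, whose carbon para to the allyloxy group is activated; incomplete equilibration at C2 leaving an epimer mixture. Step 15 makes the same demand; there the over-reaction product would be the tetralin on which the fallback for step 20 is built.
- Fallback: deactivate ring A before the acid step. Tetraol 16 is deallylated (Pd(PPh3)4, morpholine) to the phenolic tetraol F9. Acetylation of the phenoxide (Ac2O, K2CO3) gives the aryl acetate tetraol F10. Camphorsulfonic acid closes it to the bromo tetrahydrofuran acetate F11. Coupling of F11 with boronate 22 under anhydrous fluoride conditions (Pd(dppf)Cl2, CsF, 1,4-dioxane) gives 25. The fallback sets out from 16 and returns at 25.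

**Step 16.**
- What may go wrong: protodeboronation of the ortho-alkoxy arylboronate; borylation of 17 by left-over diboron followed by homocoupling; slow transmetalation between two ortho-oxygenated partners.
- Fallback: separate the two events and use an isolable slow-release boron partner. Bromide 21 is borylated as before and the crude 22 is treated with aqueous KHF2 to precipitate the potassium aryltrifluoroborate F12. F12 is purified and then coupled with 17 in a separate step (Pd(OAc)2, SPhos, K2CO3, toluene–water) to give 23. The fallback sets out from 21 and returns at 23.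

## Further compounds

F1 | step 20 | bromo aryltetralin: (1'S,2'S,3'S)-1'-[4-(benzyloxy)-3-bromo-5-methoxyphenyl]-7'-(benzyloxy)-2',3'-bis(hydroxymethyl)-6'-methoxytetralin-3'-ol | Brc1cc([C@H]2c3cc(OCc4ccccc4)c(OC)cc3C[C@@](O)(CO)[C@@H]2CO)cc(OC)c1OCc1ccccc1
F2 | step 20 | tetralin pinacol boronate (F1 with Br replaced by the pinacolboryl group) | CC1(C)OB(OC1(C)C)c1cc([C@H]2c3cc(OCc4ccccc4)c(OC)cc3C[C@@](O)(CO)[C@@H]2CO)cc(OC)c1OCc1ccccc1
F3 | step 20 | tetralin–tetrahydrofuran dimer, ring A allyl ether, rings C, D and F benzyl ethers | COc1ccc(C[C@@]2(O)CO[C@H](c3cc(OC)c(OCc7ccccc7)c(-c4cc([C@H]5c6cc(OCc7ccccc7)c(OC)cc6C[C@@](O)(CO)[C@@H]5CO)cc(OC)c4OCc4ccccc4)c3)[C@H]2CO)cc1OCC=C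
F4 | step 20 | tetralin–tetrahydrofuran dimer, ring A free phenol, rings C, D and F benzyl ethers | COc1ccc(C[C@@]2(O)CO[C@H](c3cc(OC)c(OCc7ccccc7)c(-c4cc([C@H]5c6cc(OCc7ccccc7)c(OC)cc6C[C@@](O)(CO)[C@@H]5CO)cc(OC)c4OCc4ccccc4)c3)[C@H]2CO)cc1O
F5 | step 10 | (S)-4-benzyl-3-acyl-oxazolidin-2-one imide of acid 6 | CC(C)(C)[C@H]1O[C@](CC(=O)N2[C@@H](Cc3ccccc3)COC2=O)(Cc2ccc(OC)c(OCC=C)c2)C(=O)O1
F6 | step 10 | Evans syn-aldol adduct of F5 with 13 | O[C@H](c1cc(OC)c(OCc2ccccc2)c(Br)c1)[C@@H](C(=O)N1[C@@H](Cc2ccccc2)COC1=O)[C@]1(Cc2ccc(OC)c(OCC=C)c2)O[C@H](C(C)(C)C)OC1=O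
F7 | step 13 | (S)-4-benzyl-3-acyl-oxazolidin-2-one imide of acid 10 | CC(C)(C)[C@H]1O[C@](CC(=O)N2[C@@H](Cc3ccccc3)COC2=O)(Cc2ccc(OCc3ccccc3)c(OC)c2)C(=O)O1
F8 | step 13 | Evans syn-aldol adduct of F7 with 13 | O[C@H](c1cc(OC)c(OCc2ccccc2)c(Br)c1)[C@@H](C(=O)N1[C@@H](Cc2ccccc2)COC1=O)[C@]1(Cc2ccc(OCc3ccccc3)c(OC)c2)O[C@H](C(C)(C)C)OC1=O
F9 | step 12 | phenolic tetraol (16 with ring A free phenol) | O[C@H](c1cc(OC)c(OCc2ccccc2)c(Br)c1)[C@@H](CO)[C@@](O)(Cc1ccc(OC)c(O)c1)CO
F10 | step 12 | aryl acetate tetraol (16 with ring A acetate) | O[C@H](c1cc(OC)c(OCc2ccccc2)c(Br)c1)[C@@H](CO)[C@@](O)(Cc1ccc(OC)c(OC(C)=O)c1)CO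
F11 | step 12 | bromo tetrahydrofuran acetate (17 with ring A acetate) | COc1ccc(C[C@@]2(O)CO[C@H](c3cc(OC)c(OCc4ccccc4)c(Br)c3)[C@H]2CO)cc1OC(C)=O
F12 | step 16 | potassium aryltrifluoroborate of the ring D/F half | [K+].COc1cc(C[C@@]2(O)CO[C@H](c3cc(OC)c(OCc4ccccc4)c([B-](F)(F)F)c3)[C@H]2CO)ccc1OCc1ccccc1
A1 | alternative 1 | 2,2'-bis(benzyloxy)-5'-(1,3-dioxolan-2-yl)-3,3'-dimethoxy-[1,1'-biphenyl]-5-carbaldehyde | O=Cc1cc(OC)c(OCc2ccccc2)c(-c2cc(C3OCCO3)cc(OC)c2OCc2ccccc2)c1
A2 | alternative 1 | γ-lactone from the malate dianion and A1 (benzylic centre drawn trans) | O=C1O[C@H](c2cc(OC)c(OCc3ccccc3)c(-c3cc(C4OCCO4)cc(OC)c3OCc3ccccc3)c2)[C@@H](C(=O)OC)[C@@]1(O)Cc1ccc(OCc2ccccc2)c(OC)c1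
A3 | alternative 2 | 2-aryl-3-{[(3-acetoxy-4-methoxybenzyl)oxy]methyl}oxolan-4-one (aryl = acetylated biaryl with a methyl ester on the second ring) | O=C1CO[C@H](c2cc(OC)c(OC(C)=O)c(-c3cc(C(=O)OC)cc(OC)c3OC(C)=O)c2)[C@H]1COCc1ccc(OC)c(OC(C)=O)c1
A4 | alternative 2 | 1-hydroxy-2,6-diaryl-3,7-dioxabicyclo[3.3.0]octane (ring A aryl drawn exo) | O[C@]12CO[C@H](c3cc(OC)c(OC(C)=O)c(-c4cc(C(=O)OC)cc(OC)c4OC(C)=O)c3)[C@H]1CO[C@@H]2c1ccc(OC)c(OC(C)=O)c1
A5 | alternative 3 | methyl 2-bromo-3-aryl-3-{5-(benzyloxy)-2-[3-(benzyloxy)-2-oxopropyl]-4-methoxyphenyl}propanoate (aryl = dibenzylated biaryl with a dioxolane on the second ring) | COC(=O)C(Br)[C@@H](c1cc(OC)c(OCc2ccccc2)c(-c2cc(C3OCCO3)cc(OC)c2OCc2ccccc2)c1)c1cc(OCc2ccccc2)c(OC)cc1CC(=O)COCc1ccccc1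
A6 | alternative 3 | methyl 1-aryl-7-(benzyloxy)-3-[(benzyloxy)methyl]-3-hydroxy-6-methoxytetralin-2-carboxylate | COC(=O)[C@@H]1[C@@H](c2cc(OC)c(OCc3ccccc3)c(-c3cc(C4OCCO4)cc(OC)c3OCc3ccccc3)c2)c2cc(OCc3ccccc3)c(OC)cc2C[C@@]1(O)COCc1ccccc1
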